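The runs come from a simulation with constants of no real substance.

Early in a run, the rise of target shows how fast the catalyst works, so I start there.

| flask | starting material | catalyst | temperature | remark | time |
|---|---|---|---|---|---|
| elm | 3 M | 34 mM | 65 °C | run made earlier |  |
| oak | 3 M | 76 mM | 98 °C | run made earlier |  |
| alpha | 3.0 M | 51 mM | 90 °C |  | 50 min |
| theta | 3.0 M | 51 mM | 110 °C |  | 50 min |
| epsilon | 3.0 M | 51 mM | 50 °C |  | 50 min |
| delta | 3.0 M | 51 mM | 70 °C |  | 50 min |

| elm: time / min | elm: target / % | oak: time / min | oak: target / % |
|---|---|---|---|
| 8.00 | 23 | 2.50 | 68 |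
| 15.0 | 38 | 4.00 | 73 |
| 20.0 | 45 | 6.00 | 73 |
| 30.0 | 59 | 8.00 | 74 |
| 40.0 | 65 | 12.0 | 74 |
| 60.0 | 74 | 20.0 | 77 |
| 90.0 | 77 | 30.0 | 79 |

(scatter of a reading: 2 percentage points)

- the numbers in the tables scatter with a standard deviation of 2 percentage points
- in a conversion other conformer counts as not yet reacted
- a reading or a percentage of target counts all its forms, free or not

- the flask that comes out highest in amount of target, in percent of the starting material charged, or "all alike" when all lie within 1.5 percentage points (alpha / theta / epsilon / delta / all alike)
- target at the end, in percent of the starting material charged, alpha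
- target at the end, in percent of the starting material charged, theta
- target at the end, in percent of the starting material charged, epsilon
- target at the end, in percent of the starting material charged, delta

I read each early rise as pseudo-first-order, toward the level at which it flattens, and I take its rate constant as proportional to [catalyst]. Elm stands at 45% at 20.0 min, against a top reading of 77%. Oak stands at 68% at 2.50 min, against 74% at 12.0 min, where its rise has flattened.

rate constant: elm 0.0439 min⁻¹, oak 1.00 min⁻¹

per [catalyst]: elm 1.29 L mol⁻¹ min⁻¹, oak 13.2 L mol⁻¹ min⁻¹

activation energy: 73.6 kJ mol⁻¹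

The oak value is rough: its gap is 6 percentage points, and a reading scatters by 2 points.

I carry one quantity, s = 0.383 L mol⁻¹ min⁻¹, the cold constant, read from these two runs: the rate constant per [catalyst] at 50 °C. At that temperature, the product n = s[catalyst]t counts the time constants in a hold.

At 51 mM of catalyst, the ladder of time constants runs from the hottest flask down:

theta 0.703 min

alpha 2.51 min

delta 10.4 min

epsilon 51.2 min

Delta's time constant is shorter than the hold of 50 min, and theta's and alpha's are shorter still, so I expect delta, alpha and theta at their tops. Oak and elm end 2 points apart, within the scatter, so I do not rank delta, alpha and theta.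

Epsilon's hold is about one time constant, so it stops on the rise:

n = 0.978, share used 62.4%, times elm's top: 48.0%

The forecast names theta, with alpha 80%, theta 91%, epsilon 48% and delta 76%. Its hot flasks climb on “other conformer feeding in slowly through an uncatalysed step”. I do not add that climb.

The flask gives delta highest at 81.0%, then alpha 71.4%, theta 70.3% and epsilon 52.0%. At 50.0 min, theta holds 29.7% isomer of the product, more than delta's 17.8%. Put back on epsilon, the cold constant and elm's top reading give 48.0% target, and the flask holds 52.0%.

    starting material ⇌ other conformer (K = 0.750, k = 0.00290 s⁻¹, Ea = 118 kJ mol⁻¹, ΔH = −29.0 kJ mol⁻¹)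
    starting material + catalyst → catalyst + target (k = 0.100 L mol⁻¹ s⁻¹, Ea = 73.0 kJ mol⁻¹)
    catalyst + other conformer → catalyst + isomer of the product (k = 0.180 L mol⁻¹ s⁻¹, Ea = 59.0 kJ mol⁻¹)
    crystals ⇌ target, rate k4*(cs4 - [target]) while solid is left; crystals form when [target] > cs4 (solubility = 1.50 M, k = 0.530 s⁻¹)
    (constants at 90 °C)

A neighbour of epsilon has 0.013 M of catalyst, with the same temperature and hold. There n = 0.249, which with elm's top reading gives 17.0% target. The computed flask holds 17.2% target.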